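A small charge of Sub, 0.25 M all at the start in Monday's flask, stands against 0.80 M in portions in Thursday's. In both, Ptn in a second phase passes reversibly into the reaction phase as Ptn2. There Sub + Ptn2 gives Tgt, Ptn2 alone gives Sid, Ptn2 + Tgt gives Sid3, and Sub + Tgt gives Sid2.

| flask | Sub | Ptn | temperature | remark | time | volume of the second phase over the first |
|---|---|---|---|---|---|---|
| west | 0.19 M (in portions, 4) | 1.2 M | −10 °C | run made earlier; portions every 3.0 min |  |  |
| north-east | 0.44 M (in portions, 4) | 1.2 M | 5 °C | run made earlier; portions every 3.0 min |  |  |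
| north-west | 0.83 M (in portions, 4) | 1.2 M | −10 °C | run made earlier; portions every 3.0 min |  |  |
| Thursday's | 0.80 M (in portions, 4) | 1.20 M | 5 °C | the portions of Sub follow each other after 3.0 min, the first at the start | 80 min | 1.0 |
| Monday's | 0.25 M | 1.20 M | 5 °C | everything together at the start | 80 min | 1.0 |

| run | time / min | Tgt / % |
|---|---|---|
| west | 10.0 | 0.3 |
| west | 20.0 | 0.2 |
| west | 50.0 | 3.8 |
| west | 120 | 15.5 |
| north-east | 8.00 | 0.6 |
| north-east | 20.0 | 2.8 |
| north-east | 40.0 | 7.6 |
| north-east | 60.0 | 12.8 |
| north-west | 30.0 | 1.3 |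
| north-west | 60.0 | 5.3 |
| north-west | 80.0 | 7.2 |
| north-west | 120 | 11.7 |

(readings scatter by 0.5 percentage points)
- a species is counted by the Sub in it: one Sid2 counts as two
- in the second phase: Ptn; everything else is in the first
- charges count per volume of the first phase; a concentration in a rate is the amount of a species over the volume of its own phase; every rate counts per litre of the first phase
- what may be going on: Ptn2 <-> Ptn; Sub + Ptn2 -> Tgt; Ptn2 -> Sid; Sub + Tgt -> Sid2; Ptn2 + Tgt -> Sid3
- the earlier runs hold the two phases in the same ratio of volumes as the flask asked about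
- the flask that ends with the higher amount of Tgt, in percent of the Sub charged, or "neither" when 2 percentage points or less lies between them (Thursday's / Monday's / neither)
- final Tgt, as a percentage of the Sub charged, in Thursday's
- final Tgt, as a percentage of the Sub charged, in Monday's

*What do you see first?* At −10 °C, the concentrated north-west run holds 11.7% at 120 min, less than the 15.5% of the dilute west run. I read that gap as Tgt lost to Sub.

*Count it.* With Sub roughly held, the loss is pseudo-first-order: its time constant is k c inverted, where k is the constant of Sub + Tgt and c the Sub charged. So N = k c t counts loss turnovers in time t, and Tgt made steadily keeps the fraction S = (1 − e^(−N))/N. Thursday's count over Monday's, the turnover ratio, is 3.20, whatever k is.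

*And k?* Taking Tgt's mean age as t/2, the cold pair reads 0.00732 /M/min, with the scatter of two readings in it.

*That is cold. Your flasks are not.* This is the weak spot. I assume a doubling per 10 K, a factor 2.83, giving 0.0207 /M/min: a guess. Then Monday's N is 0.414 and Thursday's 1.33.

*Yields?* The north-east run shows a lag of 10.8 min. With its count 0.547 put back, it gives 23.4% before loss at 80 min. So I commit to 19.1% for Monday's and 12.9% for Thursday's.

The forecast also names Monday's, with 20.3% (18% to 23%) for Monday's and 14.5% (12.5% to 17%) for Thursday's, noting that “the concentrated run falls behind”. My figures are lower for both.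

The flasks give 11.2% for Thursday's and 21.0% for Monday's, so Monday's ends higher.

    Ptn2 ⇌ Ptn, rate k1*([Ptn2] - [Ptn]/K1) per volume of the first phase (partition coefficient = 0.350, kL = 7.62 × 10⁻⁵ /s)
    Sub + Ptn2 → Tgt (k = 2.30 × 10⁻⁴ /M/s, Ea = 62.0 kJ/mol)
    Ptn2 → Sid (k = 1.68 × 10⁻⁴ /s, Ea = 94.0 kJ/mol)
    Sub + Tgt → Sid2 (k = 6.50 × 10⁻⁴ /M/s, Ea = 72.0 kJ/mol)
    Ptn2 + Tgt → Sid3 (k = 1.29 × 10⁻⁵ /M/s, Ea = 57.0 kJ/mol)
    (constants at 5 °C)

In Thursday's, the step from Sub + Tgt to Sid2 is the largest single effect, though not the whole of the gap: without it, Thursday's Tgt rises from 11.2% to 24.2%, still less than the 27.7% of Monday's without it. With the scheme's constant, Monday's N is 0.780, and the turnover ratio makes Thursday's 2.50, so Thursday's keeps 0.529 of Monday's fraction. A neighbour of Monday's with 0.10 M of Sub has N = 0.312, which scales Monday's Tgt to 26.0%; that flask ends at 25.6%.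

(The readings come from a simulation on assumed constants; scatter was added.)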